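4 questions stood before me, on green and grey, two flasks that differ from the earlier runs in their second substrate.

| setting | Friday's | Wednesday's | green | grey |
|---|---|---|---|---|
| starting material | 0.10 M | 0.10 M | 0.10 M | 0.10 M |
| partner | 1.3 equiv | 1.3 equiv | 1.30 equiv | 1.30 equiv |
| second substrate | 1.3 equiv | 1.6 equiv | 2.00 equiv | 2.60 equiv |
| protic impurity | 0.050 M | 0.050 M | 0.0500 M | 0.0500 M |
| remark | run made earlier | run made earlier |  |  |
| time |  |  | 6.0 h | 6.0 h |

| run | time / h | starting material / % | target / % | cross product / % |
|---|---|---|---|---|
| Friday's | 0.167 | 55.4 | 36.3 | 8.7 |
| Friday's | 0.500 | 25.0 | 59.6 | 14.9 |
| Friday's | 0.833 | 14.5 | 66.9 | 18.4 |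
| Friday's | 1.33 | 7.4 | 72.7 | 19.2 |
| Friday's | 2.00 | 4.1 | 76.4 | 20.9 |
| Friday's | 2.50 | 2.9 | 75.4 | 21.0 |
| Friday's | 3.00 | 2.0 | 76.1 | 22.2 |
| Wednesday's | 0.417 | 27.6 | 54.2 | 17.8 |
| Wednesday's | 0.833 | 13.5 | 64.4 | 21.7 |
| Wednesday's | 1.33 | 7.1 | 69.3 | 24.2 |
| Wednesday's | 1.50 | 6.4 | 71.2 | 23.8 |
| Wednesday's | 2.00 | 3.9 | 71.1 | 24.3 |
| Wednesday's | 2.50 | 2.1 | 72.4 | 25.3 |
| Wednesday's | 3.00 | 1.6 | 72.1 | 25.8 |

(standard deviation of a reading: 0.5 percentage points)

- which of these there is most of at the end, counted by the starting material in it, green (starting material / cross product / target)
- which of these there is most of at the end, counted by the starting material in it, grey (starting material / cross product / target)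
- the largest of these amounts at the end, in percent of the starting material charged, green
- the largest of these amounts at the end, in percent of the starting material charged, grey

- steps under discussion: second substrate + partner -> second product; starting material + partner -> target; second substrate + protic impurity -> quenched substrate; second substrate <-> dormant form; starting material + second substrate -> cross product

1. Starting material went two ways: with partner to target, and with second substrate to cross product. The bench rule for two competitors says the products come in the ratio of the competitors' charges, times a constant.

2. Friday's last reading gave 3.43 for target over cross product, multiplied by second substrate charged over partner charged. I called that product the split number, G, a selectivity factor. Wednesday's last reading gave 3.44, so the rule held on both readings.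

3. Wednesday's starting material was down to 1.6% by 3.00 h, and the new flasks ran 6.0 h, so I let target and cross product share the charge. My ratio was G times partner over second substrate: 2.23 in green, a target share of 69.0%, and 1.71 in grey, a share of 63.2%.

4. Partner goes into target one for one, but second substrate takes partner too, on the way to second product, so one partner per starting material gave me no border. I looked at second substrate over partner instead. The readings reached 1.23 on Wednesday. Green stood at 1.54 and grey at 2.00, both beyond that, so both my shares were stretches past what the rule had been tried on.

5. The forecast named target in green and target in grey, as I did, but at 62% and 53%, lower than my shares. Its ground was that “the impurity appears to take its share quickly, and the cross product follows the excess”.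

6. Green gave target at 68.1%, and grey gave target at 61.1%.

    second substrate + partner → second product (k = 4.70 M⁻¹ h⁻¹)
    starting material + partner → target (k = 28.0 M⁻¹ h⁻¹)
    second substrate + protic impurity → quenched substrate (k = 4.90 M⁻¹ h⁻¹)
    second substrate ⇌ dormant form (K = 1.10, k = 0.150 h⁻¹)
    starting material + second substrate → cross product (k = 6.00 M⁻¹ h⁻¹)

7. Green's end amounts put its split number at 3.32, against the 3.43 I carried. Green's target stopped at 68.1% mainly because of the step from starting material and second substrate to cross product: the run with that step struck out gave 84.8%. The flask like green but with 0.520 equiv of partner lay further still past the readings; there the split number gave a target share of 47.1%, and it ended at 35.0% target against 61.4% cross product.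

(The runs were generated by integration with constants of no real substance.)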